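**Plan**

- Retrosynthesis first cuts the chain bond C12–C13 (sulfone alkylation), giving an ω-bromofarnesyl silyl ether and a C10 ring sulfone. It then cuts two ring bonds, C1–C6 (CH to C(CH3)2) and C2–C3 (carbinol carbon to CH2), a [4+2] retron.
- Enabling feature: ring C2 carries CH3 and OH with OH trans to the side chain on C1. This is the pattern of a Diels–Alder adduct of an (E)-2-methyl-2-enal whose formyl group is later exchanged for OH with retention. C6, next to C1, is the nucleophilic terminus of a 2-silyloxy diene whose oxygen ends as a removable C5 ketone.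
- Forward: diene formation, catalytic asymmetric Diels–Alder reaction (builds the only ring), Baeyer–Villiger and Wolff–Kishner steps to remove the helpers, conversion of the CH2OH arm to a sulfone, alkylation with the farnesol-derived bromide, desulfonylation, desilylation.
- Stereochemistry: C1 comes from the chiral oxazaborolidinium catalyst (enal face). C2 follows relative to C1 from suprafacial addition to the E-enal and the retentive Baeyer–Villiger step. The three E-alkenes come from (2E,6E)-farnesol and E-selective SeO2 oxidation.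

Key step: step 2

Assumption: the (R)-oxazaborolidinium catalyst is taken to expose the enal face that leads to the (1S,2S)-configured ring, as its model for 2-methyl-2-enals predicts; if the sense proves opposite, the (S)-catalyst is used with no other change.

**Route**

Step 1
Reactants: 1 4-methylpent-1-en-3-one (isopropyl vinyl ketone)
Product: 2 tert-butyldimethyl[(4-methylpenta-1,3-dien-3-yl)oxy]silane
Conditions: TBSOTf, Et3N, CH2Cl2, 0 °C
Reagents that add atoms: tert-butyldimethylsilyl trifluoromethanesulfonate, CC(C)(C)[Si](C)(C)OS(=O)(=O)C(F)(F)F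
Why: Soft enolisation (silyl enol ether formation) removes the only enolisable proton, the isopropyl methine, and should give the cross-conjugated silyl dienol ether; no stereocentre arises.

Step 2
Reactants: 2 tert-butyldimethyl[(4-methylpenta-1,3-dien-3-yl)oxy]silane; 3 (2E)-3-formylbut-2-en-1-yl acetate [(E)-4-acetoxy-2-methylbut-2-enal]
Product: 5 [(1R,6S)-6-formyl-2,2,6-trimethyl-3-oxocyclohexyl]methyl acetate, via silyl enol ether cycloadduct 4 (not isolated)
Conditions: (R)-oxazaborolidinium triflimide [from the (R)-diphenylprolinol-derived B-(o-tolyl)oxazaborolidine and HNTf2] (20 mol %), CH2Cl2, −78 to −40 °C; then 1 M HCl, THF, 0 °C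
Reagents that add atoms: none
Why: The oxazaborolidinium ion binds the formyl oxygen of 3 and lowers its LUMO, and the fully substituted enol-ether carbon of 2 (largest HOMO coefficient) bonds to the enal β-carbon while the vinyl CH2 terminus bonds to the α-carbon in a concerted, asynchronous [4+2] cycloaddition; at the stepwise limit this is a Mukaiyama–Michael addition followed by 6-endo-trig Michael closure of the boron enolate onto the silyloxonium-activated vinyl ketone. The closest known reaction types are the oxazaborolidinium-catalysed Diels–Alder reaction of 2-methyl-2-enals with 2-silyloxy-1,3-dienes and Lewis-acid-promoted cycloadditions of silyloxy dienes that carry a fully substituted terminus. The one ring formed, the cyclohexene, closes by [4+2] cycloaddition, and its two new bonds are ring bonds C1–C6 and C2–C3 of the later cyclohexanol. The CH stereocentre is set by the catalyst, which shields one face of the s-trans enal; the quaternary formyl-bearing stereocentre follows from suprafacial addition across the E-alkene, which puts CH2OAc cis to CH3 and trans to CHO, and a stepwise closure should give the same isomer because the larger enolate branch takes the pseudo-equatorial site of the chair-like transition state. The step needs head-to-tail regiochemistry and 1,4- over 1,2-attack, both resting on the polarisation of the partners (enol-ether β-carbon as donor, enal β-carbon as acceptor); endo/exo selectivity does not matter because no further stereocentre arises. The gem-dimethyl terminus slows the reaction, which is why the strongly activating cationic boron Lewis acid is used, and the acidic work-up hydrolyses the silyl enol ether to the ketone.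

Step 3
Reactants: 5 [(1R,6S)-6-formyl-2,2,6-trimethyl-3-oxocyclohexyl]methyl acetate
Product: 6 [(1R,6S)-6-(formyloxy)-2,2,6-trimethyl-3-oxocyclohexyl]methyl acetate
Conditions: mCPBA (1.2 equiv), CH2Cl2, 0 °C to rt
Reagents that add atoms: 3-chloroperbenzoic acid, OOC(=O)c1cccc(Cl)c1
Why: Baeyer–Villiger oxidation; the peracid should add to the aldehyde faster than to the hindered ring ketone, and the tertiary ring carbon migrates with retention, so the configuration at the oxygen-bearing carbon is kept.

Step 4
Reactants: 6 [(1R,6S)-6-(formyloxy)-2,2,6-trimethyl-3-oxocyclohexyl]methyl acetate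
Product: 8 (1S,2R)-2-(hydroxymethyl)-1,3,3-trimethylcyclohexan-1-ol, via hydrazone 7 (not isolated)
Conditions: N2H4·H2O, KOH, diethylene glycol, 130 °C then 200 °C; aq. HCl work-up
Reagents that add atoms: none
Why: Wolff–Kishner reduction (Huang-Minlon variant) should turn the ketone into CH2 by loss of N2 from hydrazone 7 while the base cleaves the formate and acetate esters; the 1,4-hydroxy ketone cannot undergo retro-aldol cleavage and no stereocentre is touched.

Step 5
Reactants: 8 (1S,2R)-2-(hydroxymethyl)-1,3,3-trimethylcyclohexan-1-ol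
Product: 9 (1S,2S)-1,3,3-trimethyl-2-[(phenylsulfanyl)methyl]cyclohexan-1-ol
Conditions: PhSSPh, n-Bu3P, pyridine, 60 °C
Reagents that add atoms: diphenyl disulfide, c1ccccc1SSc1ccccc1
Why: Phosphine–disulfide thioetherification (SN2 displacement of the primary oxyphosphonium ion by thiophenolate) should be selective for the primary hydroxyl; the tertiary alcohol is not activated.

Step 6
Reactants: 9 (1S,2S)-1,3,3-trimethyl-2-[(phenylsulfanyl)methyl]cyclohexan-1-ol
Product: 10 (1S,2S)-2-[(benzenesulfonyl)methyl]-1,3,3-trimethylcyclohexan-1-ol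
Conditions: H2O2 (30 %), (NH4)6Mo7O24·4H2O (cat.), EtOH, 0 °C to rt
Reagents that add atoms: hydrogen peroxide, OO
Why: Molybdate-catalysed oxidation of sulfide to sulfone; no alkene is present at this stage and the tertiary alcohol is inert.

Step 7
Reactants: 11 (2E,6E)-farnesol
Product: 12 tert-butyl(diphenyl){[(2E,6E)-3,7,11-trimethyldodeca-2,6,10-trien-1-yl]oxy}silane
Conditions: TBDPSCl, imidazole, DMF, rt
Reagents that add atoms: tert-butyl(chloro)diphenylsilane, CC(C)(C)[Si](Cl)(c1ccccc1)c1ccccc1
Why: Standard silylation of a primary allylic alcohol; the ether must survive carbanion and dissolving-metal conditions later.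

Step 8
Reactants: 12 tert-butyl(diphenyl){[(2E,6E)-3,7,11-trimethyldodeca-2,6,10-trien-1-yl]oxy}silane
Product: 13 (2E,6E,10E)-12-[(tert-butyldiphenylsilyl)oxy]-2,6,10-trimethyldodeca-2,6,10-trien-1-ol
Conditions: SeO2 (0.3 equiv), t-BuOOH, salicylic acid (cat.), CH2Cl2, 0 °C to rt
Reagents that add atoms: selenium dioxide, O=[Se]=O (oxygen donor, regenerated by tert-butyl hydroperoxide, CC(C)(C)OO)
Why: Allylic oxidation with SeO2 (ene reaction, then [2,3]-sigmatropic shift) should attack the terminal, most electron-rich and least hindered trisubstituted alkene and oxidise the methyl group trans to the chain, giving the E-allylic alcohol.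

Step 9
Reactants: 13 (2E,6E,10E)-12-[(tert-butyldiphenylsilyl)oxy]-2,6,10-trimethyldodeca-2,6,10-trien-1-ol
Product: 14 {[(2E,6E,10E)-12-bromo-3,7,11-trimethyldodeca-2,6,10-trien-1-yl]oxy}(tert-butyl)diphenylsilane
Conditions: CBr4, PPh3, CH2Cl2, 0 °C
Reagents that add atoms: carbon tetrabromide, BrC(Br)(Br)Br
Why: Appel reaction; SN2 displacement at the primary allylic carbon should keep the E-alkene geometry.

Step 10
Reactants: 10 (1S,2S)-2-[(benzenesulfonyl)methyl]-1,3,3-trimethylcyclohexan-1-ol; 14 {[(2E,6E,10E)-12-bromo-3,7,11-trimethyldodeca-2,6,10-trien-1-yl]oxy}(tert-butyl)diphenylsilane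
Product: 16 (1S,2S)-2-[(4E,8E,12E)-1-(benzenesulfonyl)-14-[(tert-butyldiphenylsilyl)oxy]-4,8,12-trimethyltetradeca-4,8,12-trien-1-yl]-1,3,3-trimethylcyclohexan-1-ol (both epimers at the sulfone carbon), via dilithio dianion 15 (not isolated)
Conditions: n-BuLi (2.2 equiv), THF–DMPU, −78 °C; then 14, −78 to −20 °C; H2O quench
Reagents that add atoms: none
Why: Alkylation of an α-sulfonyl carbanion (as the O,C-dianion) with a primary allylic bromide by SN2 displacement joins C12 to C13; the new sulfone-bearing stereocentre forms without control, which is irrelevant because step 11 removes it.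

Step 11
Reactants: 16 the alkylated hydroxy sulfone
Product: 17 (1S,2S)-2-[(3E,7E,11E)-13-[(tert-butyldiphenylsilyl)oxy]-3,7,11-trimethyltrideca-3,7,11-trien-1-yl]-1,3,3-trimethylcyclohexan-1-ol
Conditions: Na/Hg (6 % Na), Na2HPO4, MeOH–THF, −20 °C
Reagents that add atoms: none
Why: Reductive desulfonylation by electron transfer; the sulfone is homoallylic, so no alkene migration is expected and the silyl ether is inert.

Step 12
Reactants: 17 the silyl ether of the target
Product: 18 preluffariellolide A, (2E,6E,10E)-13-[(1S,2S)-2-hydroxy-2,6,6-trimethylcyclohexyl]-3,7,11-trimethyltrideca-2,6,10-trien-1-ol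
Conditions: Bu4NF, THF, 0 °C to rt
Reagents that add atoms: none
Why: Fluoride-induced cleavage of the silyl ether; the tertiary alcohol and the three alkenes are inert.

**Compound list**

1 | 4-methylpent-1-en-3-one | C=CC(=O)C(C)C | starting material
2 | tert-butyldimethyl[(4-methylpenta-1,3-dien-3-yl)oxy]silane | C=CC(O[Si](C)(C)C(C)(C)C)=C(C)C | intermediate
3 | (2E)-3-formylbut-2-en-1-yl acetate | CC(=O)OC/C=C(\C)C=O | starting material
4 | [(1S,6S)-3-(tert-butyldimethylsilyloxy)-6-formyl-2,2,6-trimethylcyclohex-3-en-1-yl]methyl acetate | CC(=O)OC[C@H]1C(C)(C)C(O[Si](C)(C)C(C)(C)C)=CC[C@]1(C)C=O | intermediate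
5 | [(1R,6S)-6-formyl-2,2,6-trimethyl-3-oxocyclohexyl]methyl acetate | CC(=O)OC[C@H]1C(C)(C)C(=O)CC[C@]1(C)C=O | intermediate
6 | [(1R,6S)-6-(formyloxy)-2,2,6-trimethyl-3-oxocyclohexyl]methyl acetate | CC(=O)OC[C@H]1C(C)(C)C(=O)CC[C@]1(C)OC=O | intermediate
7 | (1S,2R)-4-hydrazinylidene-2-(hydroxymethyl)-1,3,3-trimethylcyclohexan-1-ol | OC[C@H]1C(C)(C)C(=NN)CC[C@]1(C)O | intermediate
8 | (1S,2R)-2-(hydroxymethyl)-1,3,3-trimethylcyclohexan-1-ol | OC[C@H]1C(C)(C)CCC[C@]1(C)O | intermediate
9 | (1S,2S)-1,3,3-trimethyl-2-[(phenylsulfanyl)methyl]cyclohexan-1-ol | c1ccccc1SC[C@H]1C(C)(C)CCC[C@]1(C)O | intermediate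
10 | (1S,2S)-2-[(benzenesulfonyl)methyl]-1,3,3-trimethylcyclohexan-1-ol | O=S(=O)(C[C@H]1C(C)(C)CCC[C@]1(C)O)c1ccccc1 | intermediate
11 | (2E,6E)-farnesol | C/C(=C\CO)CC/C=C(\C)CCC=C(C)C | starting material
12 | tert-butyl(diphenyl){[(2E,6E)-3,7,11-trimethyldodeca-2,6,10-trien-1-yl]oxy}silane | C/C(=C\CO[Si](c1ccccc1)(c1ccccc1)C(C)(C)C)CC/C=C(\C)CCC=C(C)C | intermediate
13 | (2E,6E,10E)-12-[(tert-butyldiphenylsilyl)oxy]-2,6,10-trimethyldodeca-2,6,10-trien-1-ol | C/C(=C\CO[Si](c1ccccc1)(c1ccccc1)C(C)(C)C)CC/C=C(\C)CC/C=C(\C)CO | intermediate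
14 | {[(2E,6E,10E)-12-bromo-3,7,11-trimethyldodeca-2,6,10-trien-1-yl]oxy}(tert-butyl)diphenylsilane | C/C(=C\CO[Si](c1ccccc1)(c1ccccc1)C(C)(C)C)CC/C=C(\C)CC/C=C(\C)CBr | intermediate
15 | O,C-dilithio derivative of 10 | [Li]C([C@H]1C(C)(C)CCC[C@]1(C)O[Li])S(=O)(=O)c1ccccc1 | intermediate
16 | (1S,2S)-2-[(4E,8E,12E)-1-(benzenesulfonyl)-14-[(tert-butyldiphenylsilyl)oxy]-4,8,12-trimethyltetradeca-4,8,12-trien-1-yl]-1,3,3-trimethylcyclohexan-1-ol (sulfone-carbon epimers) | C/C(=C\CO[Si](c1ccccc1)(c1ccccc1)C(C)(C)C)CC/C=C(\C)CC/C=C(\C)CC([C@H]1C(C)(C)CCC[C@]1(C)O)S(=O)(=O)c1ccccc1 | intermediate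
17 | (1S,2S)-2-[(3E,7E,11E)-13-[(tert-butyldiphenylsilyl)oxy]-3,7,11-trimethyltrideca-3,7,11-trien-1-yl]-1,3,3-trimethylcyclohexan-1-ol | C/C(=C\CO[Si](c1ccccc1)(c1ccccc1)C(C)(C)C)CC/C=C(\C)CC/C=C(\C)CC[C@H]1C(C)(C)CCC[C@]1(C)O | intermediate
18 | preluffariellolide A | C/C(=C\CO)CC/C=C(\C)CC/C=C(\C)CC[C@H]1C(C)(C)CCC[C@]1(C)O | target

**Step count and risks**

Total step count: 12. Longest linear sequence: 9 (steps 1–6 and 10–12).

Steps most likely to fail:

Step 2. Bond formation at the fully substituted diene carbon may be slow, the silyl enol ether may add 1,2 to the formyl group, or facial discrimination may be weak. The fallback builds the quaternary carbon by enolate alkylation after the cycloaddition and not in it. It sets out from 3 and comes back at 5. The same catalyst is used with the unhindered (Z)-tert-butyldimethyl(penta-1,3-dien-3-yloxy)silane F1 (from commercial pent-1-en-3-one, TBSOTf, Et3N), a diene of the class for which this cycloaddition is established. The cycloadduct, silyl enol ether F2, is hydrolysed (1 M HCl, THF) to the monomethyl keto aldehyde F3. The second methyl group is then introduced at the more substituted α-carbon through the equilibrated enolate (NaH, MeI, THF; the formyl group has no α-hydrogen), which returns to 5. The regioselectivity of this methylation is the weak point of the fallback.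

Step 10. Alkylation of the hindered α-sulfonyl carbanion may be sluggish, or proton transfer and elimination of the allylic bromide may compete. The fallback replaces the sulfone alkylation by a copper-catalysed sp3–sp3 coupling. It sets out from 8 and comes back at 17. The primary alcohol is converted into the iodide F4 (I2, PPh3, imidazole, toluene), and the tertiary alcohol is silylated to the trimethylsilyl ether F5 (TMSOTf, 2,6-lutidine). Iodine–lithium exchange (t-BuLi, Et2O, −78 °C) and transmetalation with MgBr2 give the organomagnesium bromide F6, which is coupled with 14 under Li2CuCl4 catalysis (THF, −20 °C) to the bis-silyl ether F7. K2CO3 in MeOH removes the trimethylsilyl group and gives 17, so steps 5, 6 and 11 are no longer needed.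

Step 8. Site selectivity among the three trisubstituted alkenes may be poor and over-oxidation to the enal may occur. The fallback builds the terminal allylic alcohol by cleavage and olefination. It sets out from 12 and comes back at 13. The terminal alkene is converted into the bromohydrin F8 (NBS, THF–H2O, 0 °C) and closed to the epoxide F9 (K2CO3, MeOH). Periodic acid (H5IO6, THF–Et2O) cleaves it to the aldehyde F10. A Wittig reaction with Ph3P=C(CH3)CO2Et gives the E-ester F11, and i-Bu2AlH reduction (CH2Cl2, −78 °C) gives 13.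

**Further compounds**

F1 | step 2 | (Z)-tert-butyldimethyl(penta-1,3-dien-3-yloxy)silane | C/C=C(/C=C)O[Si](C)(C)C(C)(C)C
F2 | step 2 | [(1S,6S)-3-(tert-butyldimethylsilyloxy)-6-formyl-2,6-dimethylcyclohex-3-en-1-yl]methyl acetate (C2 epimers) | CC(=O)OC[C@H]1C(C)C(O[Si](C)(C)C(C)(C)C)=CC[C@]1(C)C=O
F3 | step 2 | [(1S,6S)-6-formyl-2,6-dimethyl-3-oxocyclohexyl]methyl acetate (C2 epimers) | CC(=O)OC[C@H]1C(C)C(=O)CC[C@]1(C)C=O
F4 | step 10 | (1S,2S)-2-(iodomethyl)-1,3,3-trimethylcyclohexan-1-ol | IC[C@H]1C(C)(C)CCC[C@]1(C)O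
F5 | step 10 | {[(1S,2S)-2-(iodomethyl)-1,3,3-trimethylcyclohexyl]oxy}trimethylsilane | IC[C@H]1C(C)(C)CCC[C@]1(C)O[Si](C)(C)C
F6 | step 10 | bromo{[(1S,2S)-2,6,6-trimethyl-2-(trimethylsilyloxy)cyclohexyl]methyl}magnesium | Br[Mg]C[C@H]1C(C)(C)CCC[C@]1(C)O[Si](C)(C)C
F7 | step 10 | tert-butyl(diphenyl){[(2E,6E,10E)-3,7,11-trimethyl-13-[(1S,2S)-2,6,6-trimethyl-2-(trimethylsilyloxy)cyclohexyl]trideca-2,6,10-trien-1-yl]oxy}silane | C/C(=C\CO[Si](c1ccccc1)(c1ccccc1)C(C)(C)C)CC/C=C(\C)CC/C=C(\C)CC[C@H]1C(C)(C)CCC[C@]1(C)O[Si](C)(C)C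
F8 | step 8 | (6E,10E)-3-bromo-12-[(tert-butyldiphenylsilyl)oxy]-2,6,10-trimethyldodeca-6,10-dien-2-ol | C/C(=C\CO[Si](c1ccccc1)(c1ccccc1)C(C)(C)C)CC/C=C(\C)CCC(Br)C(C)(C)O
F9 | step 8 | tert-butyl{[(2E,6E)-9-(3,3-dimethyloxiran-2-yl)-3,7-dimethylnona-2,6-dien-1-yl]oxy}diphenylsilane | C/C(=C\CO[Si](c1ccccc1)(c1ccccc1)C(C)(C)C)CC/C=C(\C)CCC1OC1(C)C
F10 | step 8 | (4E,8E)-10-[(tert-butyldiphenylsilyl)oxy]-4,8-dimethyldeca-4,8-dienal | C/C(=C\CO[Si](c1ccccc1)(c1ccccc1)C(C)(C)C)CC/C=C(\C)CCC=O
F11 | step 8 | ethyl (2E,6E,10E)-12-[(tert-butyldiphenylsilyl)oxy]-2,6,10-trimethyldodeca-2,6,10-trienoate | C/C(=C\CO[Si](c1ccccc1)(c1ccccc1)C(C)(C)C)CC/C=C(\C)CC/C=C(\C)C(=O)OCC
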